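**Retrosynthetic overview**

1. Robustol ⇐ threefold O-demethylation of its trimethyl ether ⇐ hydrogenation of a 22-membered cycloalkene; the target is achiral.
2. The macrocycle, the only ring made in the route, is closed by ring-closing olefin metathesis at C5–C6 of the (CH2)14 tether (numbered from ring B). The precursor is an acyclic diaryl ether with a hex-5-enyl chain on ring B and a dec-9-enyl chain on ring A.
3. Enabling feature: the tether is fourteen unfunctionalised CH2 groups joining C4 of the pyrogallol ring B to C5 of the resorcinol ring A, and the rings are already tied by the ether O between C1 of ring A (meta to the tether) and C1 of ring B (para to the tether). Any tether bond could therefore be the closure site. C5–C6 is chosen because it lies at least four CH2 groups from either arene and because both halves then come from symmetrical dienes (hexa-1,5-diene, deca-1,9-diene).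
4. Diene ⇐ copper-catalysed Ullmann diaryl ether coupling of a 4-alkenyl-2,6-dimethoxyphenol with a 3-alkenyl-5-methoxybromobenzene; each half ⇐ hydroboration/B-alkyl Suzuki coupling of a diene with a commercial haloarene.
5. Ring order: both arenes are bought; the 22-membered meta,para-cyclophane ring is formed in step 4 and saturated in step 5.

Key step: step 4

Remark: the target has no stereocentre; the tether carbons are numbered C1 (on ring B) to C14 (on ring A), and the geometry of the olefin made in step 4 is erased in step 5, so compound 10 is drawn as the E isomer expected to predominate.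

**Route**

Step 1
Reactants: 1 hexa-1,5-diene; 2 4-bromo-2,6-dimethoxyphenol
Product: 4 4-(hex-5-en-1-yl)-2,6-dimethoxyphenol, via 9-(hex-5-en-1-yl)-9-borabicyclo[3.3.1]nonane 3 (not isolated)
Conditions: 9-BBN (0.5 M in THF, 1.3 equiv relative to 2), 1 (6 equiv), THF, 0 °C to rt; excess 1 removed in vacuo; then 2, Pd(OAc)2 (3 mol %), SPhos (6 mol %), K3PO4 (3 M aq, 4 equiv), THF, 65 °C
Reagents that add atoms: none
Why: Anti-Markovnikov hydroboration of one vinyl group of the excess diene followed by B-alkyl Suzuki–Miyaura coupling, in which SPhos-ligated zerovalent palladium inserts into the C–Br bond of the potassium phenoxide of 2 and the base-activated primary alkylborane transmetalates faster than β-hydride elimination can intervene, the free phenol being tolerated as its salt.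

Step 2
Reactants: 5 deca-1,9-diene; 6 1-bromo-3-iodo-5-methoxybenzene
Product: 8 1-bromo-3-(dec-9-en-1-yl)-5-methoxybenzene, via 9-(dec-9-en-1-yl)-9-borabicyclo[3.3.1]nonane 7 (not isolated)
Conditions: 9-BBN (0.5 M in THF, 1.1 equiv relative to 6), 5 (4 equiv), THF, 0 °C to rt; then 6, Pd(dppf)Cl2 (3 mol %), K3PO4 (3 M aq, 3 equiv), DMF/THF, rt
Reagents that add atoms: none
Why: The same hydroboration/B-alkyl Suzuki–Miyaura sequence, made chemoselective by the much faster oxidative addition of zerovalent palladium into C–I than into C–Br at room temperature, so that the bromide is kept for step 3.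

Step 3
Reactants: 4 4-(hex-5-en-1-yl)-2,6-dimethoxyphenol; 8 1-bromo-3-(dec-9-en-1-yl)-5-methoxybenzene
Product: 9 2-[3-(dec-9-en-1-yl)-5-methoxyphenoxy]-5-(hex-5-en-1-yl)-1,3-dimethoxybenzene
Conditions: 4 (1.2 equiv), CuI (10 mol %), picolinic acid (20 mol %), K3PO4 (2 equiv), DMSO, 90 °C, argon
Reagents that add atoms: none
Why: Ullmann-type diaryl ether synthesis in which the picolinate-ligated monovalent copper phenoxide of 4 reacts with the unhindered aryl bromide 8 by oxidative addition and C–O reductive elimination, a ligand system suited to 2,6-disubstituted phenols and inert towards isolated terminal olefins.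

Step 4
Reactants: 9 2-[3-(dec-9-en-1-yl)-5-methoxyphenoxy]-5-(hex-5-en-1-yl)-1,3-dimethoxybenzene
Product: 10 tri-O-methyl-5,6-didehydrorobustol, the 22-membered cycloalkene in which C4 of ring B and C5 of ring A are joined by a –(CH2)4–CH=CH–(CH2)8– tether (E olefin drawn)
Conditions: second-generation Grubbs catalyst RuCl2(=CHPh)(H2IMes)(PCy3) (10 mol %, added in two portions), 1,4-benzoquinone (20 mol %), CH2Cl2 (1 mM in 9), 40 °C, argon sparge
Reagents that add atoms: none
Why: Ring-closing olefin metathesis by the Chauvin mechanism: the ruthenium benzylidene exchanges onto one terminal vinyl group, the resulting alkylidene adds to the second vinyl group of the same molecule in a [2+2] step, and cycloreversion of the ruthenacyclobutane releases the C5=C6 olefin and a ruthenium methylidene, the loss of ethene from the sparged solution driving the sequence forward. The closest known reaction type is the macrocyclising ring-closing metathesis of α,ω-dienes hung on biaryl or diaryl ether hinges, which is well established for large-ring cyclophanes of about this size. The one ring closed is the 22-membered meta,para-cyclophane ring, formed by end-to-end macrocyclic closure of two monosubstituted olefins. No stereocentre is created, and the olefin geometry (E expected to dominate under thermodynamic control in a ring of this size) is irrelevant because step 5 saturates the bond. The selectivity needed is ring closure over acyclic diene metathesis oligomerisation and over double-bond migration; it should be secured by high dilution with portionwise catalyst addition, by the substrate itself, whose two olefins are unhindered vinyl groups insulated from each arene by at least four CH2 groups and held in one molecule by the bent C–O–C hinge, and by 1,4-benzoquinone, which intercepts ruthenium hydrides. Because metathesis is reversible, linear oligomers formed along the way are expected to back-bite to the strain-free monomeric ring under these conditions.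

Step 5
Reactants: 10 tri-O-methyl-5,6-didehydrorobustol
Product: 11 tri-O-methylrobustol, the saturated macrocycle with a (CH2)14 tether and three OMe groups (C3 of ring A, C2 and C6 of ring B)
Conditions: H2 (1 atm), Pd/C (10 wt % Pd), EtOAc, rt
Reagents that add atoms: none
Why: Heterogeneous catalytic hydrogenation of an unhindered 1,2-disubstituted olefin should convert either alkene isomer into the same saturated tether, leaving the aryl methyl ethers and the diaryl ether untouched.

Step 6
Reactants: 11 tri-O-methylrobustol
Product: 12 robustol
Conditions: BBr3 (6 equiv), CH2Cl2, −78 °C to rt; then MeOH, H2O, 0 °C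
Reagents that add atoms: none
Why: Lewis acid-mediated aryl methyl ether cleavage (BBr3 demethylation), in which boron coordinates each methoxy oxygen and bromide removes the methyl group by SN2 attack, while the diaryl ether has no sp3 carbon on oxygen and should survive, the aryl borates being hydrolysed to the three phenols on work-up.

**Compound list**

1 | hexa-1,5-diene | C=CCCC=C | starting material
2 | 4-bromo-2,6-dimethoxyphenol | COc1cc(Br)cc(OC)c1O | starting material
3 | 9-(hex-5-en-1-yl)-9-borabicyclo[3.3.1]nonane | C=CCCCCB1C2CCCC1CCC2 | intermediate
4 | 4-(hex-5-en-1-yl)-2,6-dimethoxyphenol | COc1cc(CCCCC=C)cc(OC)c1O | intermediate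
5 | deca-1,9-diene | C=CCCCCCCC=C | starting material
6 | 1-bromo-3-iodo-5-methoxybenzene | COc1cc(Br)cc(I)c1 | starting material
7 | 9-(dec-9-en-1-yl)-9-borabicyclo[3.3.1]nonane | C=CCCCCCCCCB1C2CCCC1CCC2 | intermediate
8 | 1-bromo-3-(dec-9-en-1-yl)-5-methoxybenzene | COc1cc(Br)cc(CCCCCCCCC=C)c1 | intermediate
9 | 2-[3-(dec-9-en-1-yl)-5-methoxyphenoxy]-5-(hex-5-en-1-yl)-1,3-dimethoxybenzene | COc1cc(CCCCCCCCC=C)cc(Oc2c(OC)cc(CCCCC=C)cc2OC)c1 | intermediate
10 | tri-O-methyl-5,6-didehydrorobustol (22-membered cycloalkene, E olefin at C5=C6 of the tether) | COc1cc2cc(c1)Oc1c(OC)cc(cc1OC)CCCC/C=C/CCCCCCCC2 | intermediate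
11 | tri-O-methylrobustol (saturated 22-membered macrocycle, three OMe) | COc1cc2cc(c1)Oc1c(OC)cc(cc1OC)CCCCCCCCCCCCCC2 | intermediate
12 | robustol | Oc1cc2cc(c1)Oc1c(O)cc(cc1O)CCCCCCCCCCCCCC2 | target

**Step count**

Total steps: 6. Longest linear sequence: 5 steps (step 1 or 2, then steps 3, 4, 5, 6).

**Steps most likely to fail**

Step 3. The di-ortho-substituted, electron-rich phenoxide may be arylated too slowly on copper, so that hydrodebromination of the aryl bromide and oxidative degradation of the phenol outrun C–O bond formation. The fallback replaces the Ullmann coupling by a Chan–Lam–Evans oxidative coupling. It sets out from 8, which is converted by bromine–lithium exchange (n-BuLi, THF, −78 °C), borylation with B(OiPr)3 and acidic work-up into [3-(dec-9-en-1-yl)-5-methoxyphenyl]boronic acid F1. F1 and phenol 4 are then joined with Cu(OAc)2, pyridine and 4 Å molecular sieves in CH2Cl2 under air at rt, a coupling that passes through a trivalent copper aryl phenoxide and is known to accept 2,6-disubstituted phenols. The fallback comes back to the route at 9.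

Step 4. Intermolecular metathesis may compete with closure and give oligomers, and ruthenium hydride-induced double-bond migration before closure would give ring-contracted homologues that cannot be separated after hydrogenation. The fallback forms the same C5=C6 bond by intramolecular McMurry coupling. It sets out from 9, whose two vinyl groups are cleaved (OsO4 cat., NaIO4, 2,6-lutidine, dioxane/H2O, rt) to the dialdehyde 9-{3-[2,6-dimethoxy-4-(5-oxopentyl)phenoxy]-5-methoxyphenyl}nonanal F2. Slow syringe-pump addition of F2 to low-valent titanium (TiCl3, Zn–Cu couple, DME, reflux) should close the 22-membered ring by reductive carbonyl coupling. The fallback comes back to the route at 10.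

Step 1. Twofold hydroboration of the diene would give a bis-borane that links two arenes, and slow oxidative addition into the electron-rich phenoxide bromide would leave time for protodeboronation and for palladium hydride-mediated migration of the terminal double bond. The fallback avoids both the borane and the free phenol. It sets out from 2, which is protected (MOMCl, iPr2NEt, CH2Cl2, 0 °C to rt) as 5-bromo-1,3-dimethoxy-2-(methoxymethoxy)benzene F3. Kumada–Corriu coupling of F3 with hex-5-en-1-ylmagnesium bromide F4 (made from commercial 6-bromohex-1-ene and Mg in THF), catalysed by Pd(dppf)Cl2 in THF at 50 °C, should give 5-(hex-5-en-1-yl)-1,3-dimethoxy-2-(methoxymethoxy)benzene F5. Acetal cleavage (HCl, MeOH, rt) then comes back to the route at 4.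

**Further compounds**

F1 | step 3 | [3-(dec-9-en-1-yl)-5-methoxyphenyl]boronic acid | COc1cc(CCCCCCCCC=C)cc(B(O)O)c1
F2 | step 4 | 9-{3-[2,6-dimethoxy-4-(5-oxopentyl)phenoxy]-5-methoxyphenyl}nonanal | COc1cc(CCCCCCCCC=O)cc(Oc2c(OC)cc(CCCCC=O)cc2OC)c1
F3 | step 1 | 5-bromo-1,3-dimethoxy-2-(methoxymethoxy)benzene | COCOc1c(OC)cc(Br)cc1OC
F4 | step 1 | hex-5-en-1-ylmagnesium bromide | C=CCCCC[Mg]Br
F5 | step 1 | 5-(hex-5-en-1-yl)-1,3-dimethoxy-2-(methoxymethoxy)benzene | COCOc1c(OC)cc(CCCCC=C)cc1OC
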